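**Retrosynthetic overview**
1. Target 18 ⇐ carbonylative ethylation of vinyl bromide 17 (enone installed last) ⇐ O-methylation of hydroxy-α-pyrone 16.
2. 16 ⇐ α-chlorocyclobutanone 11 + dianion of β-ketoester 13: a C-nucleophile-triggered semibenzilic ring contraction (cyclobutanone → cyclopropyl ketone) whose former C=O carbon becomes pyrone C-6, followed by lactonisation.
3. 11 ⇐ bicyclo[3.2.0]heptenone 9 (α-methylation, exo-chlorination) ⇐ hydroxy acid 7 by Rosini vinylketene/alkene bicyclisation.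
4. 7 ⇐ aldehyde 5 + propanoic acid; 5 ⇐ propanal + dienol 3 (Ir/enamine allylation sets the only externally controlled stereocentre, the later C-4); 3 ⇐ 2-bromoacrolein + vinylmagnesium bromide.
5. Ring order: cyclopentene and cyclobutanone together → cyclopropane (by contraction of the four-membered ring) → pyranone.

Assumption: 2-bromoacrolein is bought (otherwise one step from acrolein), and the ligand enantiomer of the Ir catalyst in step 2 is taken to be the one that delivers the (3R) product.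

**Step 1**
Reactants: 1 2-bromoprop-2-enal; 2 vinylmagnesium bromide
Product: 3 (±)-2-bromopenta-1,4-dien-3-ol
Conditions: THF, −78 °C; aq. NH4Cl
Reagents that add atoms: none
Why: Grignard 1,2-addition to the enal carbonyl; the racemic carbinol centre is erased on ionisation in step 2.

**Step 2**
Reactants: 3 (±)-2-bromopenta-1,4-dien-3-ol; 4 propanal
Product: 5 (2R,3R)-3-(1-bromoethenyl)-2-methylpent-4-enal
Conditions: [Ir(cod)Cl]2 (3 mol%), phosphoramidite–olefin ligand (Carreira ligand, 12 mol%; the antipode that gives the (3R)-aldehyde), (S)-α,α-bis[3,5-bis(trifluoromethyl)phenyl]prolinol TMS ether (10 mol%), (MeO)2P(O)OH (promoter), propanal (3 equiv), DCE, 25 °C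
Reagents that add atoms: none
Why: Stereodivergent dual Ir/enamine α-allylation of a linear aldehyde (Carreira type): acid-promoted ionisation of 3 through its unsubstituted vinyl group gives an Ir–π-allyl that the propanal enamine attacks at the substituted terminus, the Ir/ligand setting C-3 (R) and the amine setting C-2 (which is erased in step 4).

**Step 3**
Reactants: 5 (2R,3R)-3-(1-bromoethenyl)-2-methylpent-4-enal; 6 propanoic acid (as its dilithium dianion)
Product: 7 (4R,5R)-5-(1-bromoethenyl)-3-hydroxy-2,4-dimethylhept-6-enoic acid (C-2/C-3 epimer mixture)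
Conditions: 6, LDA (2.1 equiv), THF/DMPU, 0 °C; then 5, −78 °C; 1 M HCl
Reagents that add atoms: none
Why: Carboxylic acid dianion aldol addition (Ivanov type) to the aldehyde; the new C-2/C-3 centres need no control because both become sp2 in step 4.

**Step 4**
Reactants: 7 (4R,5R)-5-(1-bromoethenyl)-3-hydroxy-2,4-dimethylhept-6-enoic acid
Product: 9 (1R,2R,5R)-2-(1-bromoethenyl)-3,5-dimethylbicyclo[3.2.0]hept-3-en-6-one, via vinylketene 8 (not isolated)
Conditions: KOAc (2 equiv), Ac2O, 23 °C, 2 h; then 120 °C, 4 h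
Reagents that add atoms: none
Why: Rosini bicyclisation (acetylation/mixed anhydride, elimination to vinylketene 8, intramolecular ketene–alkene [2+2]); the electron-richer vinyl group reacts rather than the deactivated bromovinyl group, and the A(1,3)-controlled transition state (C–H eclipsing the vinyl group) places the bromovinyl group exo, which fixes the cis-fused bridgeheads C-1 and C-5 relative to C-2.

**Step 5**
Reactants: 9 (1R,2R,5R)-2-(1-bromoethenyl)-3,5-dimethylbicyclo[3.2.0]hept-3-en-6-one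
Product: 10 (1R,2R,5R,7S)-2-(1-bromoethenyl)-3,5,7-trimethylbicyclo[3.2.0]hept-3-en-6-one
Conditions: LDA (1.05 equiv), THF, −78 °C; MeI, −78 → −30 °C
Reagents that add atoms: iodomethane CI
Why: Kinetic enolate alkylation, regiospecific because C-5 is quaternary and only C-7 can enolise; MeI enters from the convex exo face, and the C-7 configuration is reset in step 6.

**Step 6**
Reactants: 10 (1R,2R,5R,7S)-2-(1-bromoethenyl)-3,5,7-trimethylbicyclo[3.2.0]hept-3-en-6-one
Product: 11 (1R,2R,5S,7S)-2-(1-bromoethenyl)-7-chloro-3,5,7-trimethylbicyclo[3.2.0]hept-3-en-6-one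
Conditions: LiHMDS (1.2 equiv), THF, −78 °C; NCS, −78 → 0 °C; aq. NH4Cl
Reagents that add atoms: N-chlorosuccinimide O=C1CCC(=O)N1Cl
Why: Electrophilic α-chlorination of the tetrasubstituted lithium enolate from the convex exo face gives the 7-exo-chloro-7-endo-methyl ketone, the geometry needed for the contraction.

**Step 7**
Reactants: 12 methyl propanoate (2 equiv)
Product: 13 methyl 2-methyl-3-oxopentanoate (racemic)
Conditions: NaH (0.6 equiv per ester), cat. MeOH, THF, reflux; AcOH
Reagents that add atoms: none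
Why: Claisen self-condensation, driven to completion by deprotonation of the β-ketoester product.

**Step 8**
Reactants: 11 (1R,2R,5S,7S)-2-(1-bromoethenyl)-7-chloro-3,5,7-trimethylbicyclo[3.2.0]hept-3-en-6-one; 13 methyl 2-methyl-3-oxopentanoate (as its dilithium dianion)
Product: 16 6-[(1S,4R,5R,6S)-4-(1-bromoethenyl)-1,3,6-trimethylbicyclo[3.1.0]hex-2-en-6-yl]-4-hydroxy-3,5-dimethyl-2H-pyran-2-one, via chlorohydrin aldolate 14 (not isolated), via triketide ester 15 (not isolated)
Conditions: 13 (2.2 equiv), LDA (4.4 equiv), THF, 0 °C; 11, −78 → 23 °C; AcOH (to neutral); DBU (5 equiv), 50 °C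
Reagents that add atoms: none
Why: Proposed new method: a carbon-nucleophile-triggered semibenzilic (quasi-Favorskii) ring contraction in which the γ-carbanion of the β-ketoester dianion adds to the non-enolisable cyclobutanone C=O of 11 (both α-carbons are fully substituted, so deprotonation cannot compete) and the tertiary lithium alkoxide 14 collapses by 1,2-shift of the C5–C6 ring bond onto C-7 with backside displacement of the pseudo-equatorial exo chloride (inversion at C-7, retention at the migrating quaternary carbon), which closes the cyclopropane, sets the quaternary centre (methyl endo, acyl exo) and gives triketide 15 that DBU lactonises to the 4-hydroxy-2-pyranone; the closest known reaction type is the hydroxide-, alkoxide-, hydride- or simple Grignard-triggered semibenzilic contraction of 2-halocyclobutanones, in which a 1,3-dicarbonyl dianion has not been used as trigger.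

**Step 9**
Reactants: 16 6-[(1S,4R,5R,6S)-4-(1-bromoethenyl)-1,3,6-trimethylbicyclo[3.1.0]hex-2-en-6-yl]-4-hydroxy-3,5-dimethyl-2H-pyran-2-one
Product: 17 2-[(1S,4R,5R,6S)-4-(1-bromoethenyl)-1,3,6-trimethylbicyclo[3.1.0]hex-2-en-6-yl]-6-methoxy-3,5-dimethyl-4H-pyran-4-one
Conditions: MeOTf (1.3 equiv), CH2Cl2, 0 → 23 °C; sat. aq. NaHCO3
Reagents that add atoms: methyl trifluoromethanesulfonate COS(=O)(=O)C(F)(F)F
Why: Regioselective O-methylation of the neutral 4-hydroxy-2-pyranone at the lactone carbonyl oxygen by a hard methylating agent, followed by proton loss, gives the α-methoxy-γ-pyrone (established selectivity for 3,5-dimethyl-4-hydroxy-2-pyranones).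

**Step 10**
Reactants: 17 2-[(1S,4R,5R,6S)-4-(1-bromoethenyl)-1,3,6-trimethylbicyclo[3.1.0]hex-2-en-6-yl]-6-methoxy-3,5-dimethyl-4H-pyran-4-one
Product: 18 2-methoxy-3,5-dimethyl-6-[(1S,4R,5R,6S)-1,3,6-trimethyl-4-(3-oxopent-1-en-2-yl)bicyclo[3.1.0]hex-2-en-6-yl]-4H-pyran-4-one
Conditions: CO (3 atm), Et3B (1.5 equiv), Pd(PPh3)4 (5 mol%), K3PO4 (3 equiv), dioxane/H2O, BHT (cat.), 50 °C
Reagents that add atoms: carbon monoxide [C-]#[O+]; triethylborane CCB(CC)CC
Why: Carbonylative Suzuki–Miyaura coupling (oxidative addition of the vinyl bromide, CO insertion to the acyl-palladium, ethyl transfer from the borate, reductive elimination) gives the α-methylene ethyl ketone under mildly basic conditions that leave all four stereocentres untouched.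

**Compound list**
1 | 2-bromoprop-2-enal (2-bromoacrolein) | C=C(Br)C=O | starting material
2 | vinylmagnesium bromide | C=C[Mg]Br | starting material
3 | (±)-2-bromopenta-1,4-dien-3-ol | C=CC(O)C(Br)=C | intermediate
4 | propanal | CCC=O | starting material
5 | (2R,3R)-3-(1-bromoethenyl)-2-methylpent-4-enal | O=C[C@H](C)[C@H](C(Br)=C)C=C | intermediate
6 | propanoic acid | CCC(=O)O | starting material
7 | (4R,5R)-5-(1-bromoethenyl)-3-hydroxy-2,4-dimethylhept-6-enoic acid (C-2/C-3 epimers) | OC(=O)C(C)C(O)[C@H](C)[C@H](C(Br)=C)C=C | intermediate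
8 | (3Z,5R)-5-(1-bromoethenyl)-2,4-dimethylhepta-1,3,6-trien-1-one (vinylketene) | O=C=C(C)/C=C(/C)[C@H](C(Br)=C)C=C | intermediate (not isolated)
9 | (1R,2R,5R)-2-(1-bromoethenyl)-3,5-dimethylbicyclo[3.2.0]hept-3-en-6-one (bromovinyl exo) | O=C1C[C@@H]2[C@@H](C(Br)=C)C(C)=C[C@]12C | intermediate
10 | (1R,2R,5R,7S)-2-(1-bromoethenyl)-3,5,7-trimethylbicyclo[3.2.0]hept-3-en-6-one (7-exo-methyl) | O=C1[C@@H](C)[C@@H]2[C@@H](C(Br)=C)C(C)=C[C@]12C | intermediate
11 | (1R,2R,5S,7S)-2-(1-bromoethenyl)-7-chloro-3,5,7-trimethylbicyclo[3.2.0]hept-3-en-6-one (7-exo-Cl, 7-endo-Me) | O=C1[C@@](C)(Cl)[C@@H]2[C@@H](C(Br)=C)C(C)=C[C@]12C | intermediate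
12 | methyl propanoate | CCC(=O)OC | starting material
13 | methyl 2-methyl-3-oxopentanoate (racemic) | CCC(=O)C(C)C(=O)OC | intermediate
14 | methyl 4-[(1R,2R,5S,7S)-2-(1-bromoethenyl)-7-chloro-6-hydroxy-3,5,7-trimethylbicyclo[3.2.0]hept-3-en-6-yl]-2-methyl-3-oxopentanoate (chlorohydrin aldolate, present as Li alkoxide; C-6 and chain centres unassigned) | COC(=O)C(C)C(=O)C(C)C1(O)[C@@](C)(Cl)[C@@H]2[C@@H](C(Br)=C)C(C)=C[C@]12C | intermediate (not isolated)
15 | methyl 5-[(1S,4R,5R,6S)-4-(1-bromoethenyl)-1,3,6-trimethylbicyclo[3.1.0]hex-2-en-6-yl]-2,4-dimethyl-3,5-dioxopentanoate (triketide ester; chain centres epimeric) | C=C(Br)[C@H]1C(C)=C[C@@]2(C)[C@@H]1[C@]2(C)C(=O)C(C)C(=O)C(C)C(=O)OC | intermediate (not isolated)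
16 | 6-[(1S,4R,5R,6S)-4-(1-bromoethenyl)-1,3,6-trimethylbicyclo[3.1.0]hex-2-en-6-yl]-4-hydroxy-3,5-dimethyl-2H-pyran-2-one | C=C(Br)[C@H]1C(C)=C[C@@]2(C)[C@@H]1[C@]2(C)c1oc(=O)c(C)c(O)c1C | intermediate
17 | 2-[(1S,4R,5R,6S)-4-(1-bromoethenyl)-1,3,6-trimethylbicyclo[3.1.0]hex-2-en-6-yl]-6-methoxy-3,5-dimethyl-4H-pyran-4-one | C=C(Br)[C@H]1C(C)=C[C@@]2(C)[C@@H]1[C@]2(C)c1oc(OC)c(C)c(=O)c1C | intermediate
18 | 2-methoxy-3,5-dimethyl-6-[(1S,4R,5R,6S)-1,3,6-trimethyl-4-(3-oxopent-1-en-2-yl)bicyclo[3.1.0]hex-2-en-6-yl]-4H-pyran-4-one (side chain trans to the cyclopropane, pyranone exo) | C=C(C(=O)CC)[C@H]1C(C)=C[C@@]2(C)[C@@H]1[C@]2(C)c1oc(OC)c(C)c(=O)c1C | target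

**Step count**
Total steps: 10. Longest linear sequence: 9 (steps 1–6 and 8–10; step 7 is a one-step side branch).

**Three steps most likely to fail**

Step 8 (the proposed new ring contraction). The risks are slow or reversible addition of the secondary carbanion to the doubly neopentyl carbonyl, halophilic attack on the tertiary chloride, and ring opening instead of contraction. The fallback uses known chemistry, sets out from 11 and comes back at 15. Compound 11 is contracted with aqueous KOH in dioxane (classical hydroxide-triggered semibenzilic contraction, same stereochemical course) to (1S,4R,5R,6S)-4-(1-bromoethenyl)-1,3,6-trimethylbicyclo[3.1.0]hex-2-ene-6-carboxylic acid F9. Carbonyldiimidazole in THF converts it into [(1S,4R,5R,6S)-4-(1-bromoethenyl)-1,3,6-trimethylbicyclo[3.1.0]hex-2-en-6-yl](1H-imidazol-1-yl)methanone F10. C-Acylation of the dilithium dianion of 13 with F10 gives triketide 15, which DBU closes to 16 as in step 8.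

Step 2 (Ir/enamine allylation). A 1-bromovinyl carbinol lies outside the proven aryl/alkenyl scope and may ionise poorly. The fallback is a chirality-transfer Claisen route; it sets out from 1 and comes back at 10, so it also replaces steps 3–5. Compound 1 is olefinated with 1-(triphenylphosphoranylidene)propan-2-one to (3E)-5-bromohexa-3,5-dien-2-one F1. CBS reduction ((R)-Me-CBS, BH3·SMe2) gives (2S,3E)-5-bromohexa-3,5-dien-2-ol F2, and propanoyl chloride/pyridine gives (2S,3E)-5-bromohexa-3,5-dien-2-yl propanoate F3. Ireland–Claisen rearrangement (LDA, TMSCl, THF, −78 → 23 °C; chair transition state with 1,3-chirality transfer) gives (3R,4E)-3-(1-bromoethenyl)-2-methylhex-4-enoic acid F4. LiAlH4 gives (3R,4E)-3-(1-bromoethenyl)-2-methylhex-4-en-1-ol F5, and Dess–Martin oxidation gives (3R,4E)-3-(1-bromoethenyl)-2-methylhex-4-enal F6. Aldol addition of the dianion of 6 gives (5R,6E)-5-(1-bromoethenyl)-3-hydroxy-2,4-dimethyloct-6-enoic acid F7. Rosini bicyclisation (KOAc, Ac2O, 120 °C) through (3Z,5R,6E)-5-(1-bromoethenyl)-2,4-dimethylocta-1,3,6-trien-1-one F8 delivers 10 directly, because the E-propenyl group brings in the 7-exo-methyl group.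

Step 10 (carbonylative coupling). The risks are direct ethylation without CO insertion and slow oxidative addition at the hindered 1,1-disubstituted vinyl bromide. The fallback sets out from 17 and comes back at 18. Compound 17 is coupled with propanal 4 under Nozaki–Hiyama–Kishi conditions (CrCl2, cat. NiCl2, DMF, 23 °C) to 2-[(1S,4R,5R,6S)-4-(3-hydroxypent-1-en-2-yl)-1,3,6-trimethylbicyclo[3.1.0]hex-2-en-6-yl]-6-methoxy-3,5-dimethyl-4H-pyran-4-one F11 (carbinol epimers), and Dess–Martin oxidation gives 18.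

**Further compounds**
F1 | step 2 | (3E)-5-bromohexa-3,5-dien-2-one | CC(=O)/C=C/C(Br)=C
F2 | step 2 | (2S,3E)-5-bromohexa-3,5-dien-2-ol | C[C@H](O)/C=C/C(Br)=C
F3 | step 2 | (2S,3E)-5-bromohexa-3,5-dien-2-yl propanoate | CCC(=O)O[C@@H](C)/C=C/C(Br)=C
F4 | step 2 | (3R,4E)-3-(1-bromoethenyl)-2-methylhex-4-enoic acid (C-2 epimers) | OC(=O)C(C)[C@H](C(Br)=C)/C=C/C
F5 | step 2 | (3R,4E)-3-(1-bromoethenyl)-2-methylhex-4-en-1-ol | OCC(C)[C@H](C(Br)=C)/C=C/C
F6 | step 2 | (3R,4E)-3-(1-bromoethenyl)-2-methylhex-4-enal | O=CC(C)[C@H](C(Br)=C)/C=C/C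
F7 | step 2 | (5R,6E)-5-(1-bromoethenyl)-3-hydroxy-2,4-dimethyloct-6-enoic acid | OC(=O)C(C)C(O)C(C)[C@H](C(Br)=C)/C=C/C
F8 | step 2 | (3Z,5R,6E)-5-(1-bromoethenyl)-2,4-dimethylocta-1,3,6-trien-1-one | O=C=C(C)/C=C(/C)[C@H](C(Br)=C)/C=C/C
F9 | step 8 | (1S,4R,5R,6S)-4-(1-bromoethenyl)-1,3,6-trimethylbicyclo[3.1.0]hex-2-ene-6-carboxylic acid | C=C(Br)[C@H]1C(C)=C[C@@]2(C)[C@@H]1[C@]2(C)C(=O)O
F10 | step 8 | [(1S,4R,5R,6S)-4-(1-bromoethenyl)-1,3,6-trimethylbicyclo[3.1.0]hex-2-en-6-yl](1H-imidazol-1-yl)methanone | C=C(Br)[C@H]1C(C)=C[C@@]2(C)[C@@H]1[C@]2(C)C(=O)n1ccnc1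
F11 | step 10 | 2-[(1S,4R,5R,6S)-4-(3-hydroxypent-1-en-2-yl)-1,3,6-trimethylbicyclo[3.1.0]hex-2-en-6-yl]-6-methoxy-3,5-dimethyl-4H-pyran-4-one | C=C(C(O)CC)[C@H]1C(C)=C[C@@]2(C)[C@@H]1[C@]2(C)c1oc(OC)c(C)c(=O)c1C
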